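Start with the easy step: salt in the second phase turns spent carrier into fresh carrier, and fresh carrier then turns substrate into product.

    spent carrier + salt in the second phase ⇌ fresh carrier + spent salt in the second phase (K1 = 3.1, k1 = 774 M⁻¹ s⁻¹)
    substrate + fresh carrier ⇌ product + spent carrier (K2 = 0.888, k2 = 1340 M⁻¹ s⁻¹)

substrate 0.50 mM; salt in the second phase 1.05 equiv; spent carrier 12 mol%; volume of the second phase over the first 0.25

- in the second phase: salt in the second phase, spent salt in the second phase; everything else is in the first
- charges count per volume of the first phase; a concentration in a rate is the amount of a species over the volume of its own phase; every rate counts per litre of the first phase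
- charge of substrate (flask): 0.50 mM

* the form that holds most of the catalyst when 5.0% of the substrate are converted (fresh carrier / spent carrier)
* its share of the catalyst then
* apparent order in spent carrier when 5.0% of the substrate are converted (percent change of the rate of making product for one percent more spent carrier charged)

Take regeneration first. In this flask the salt stands at 2.10 mM in its own small phase, so each spent carrier turns fresh at 1.63 s⁻¹. On this step by itself, the 0.0600 mM of catalyst moves over towards the fresh form.

Now add use: substrate takes each fresh carrier back at 0.670 s⁻¹, slower than regeneration. The two balance at 70.8% fresh. Call this the fresh share, regeneration over regeneration plus use. On this reckoning fresh carrier holds most of the catalyst, which makes it the resting state.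

Then add the rest. At 5.0% conversion, salt has been used for the product made and for the fresh carrier standing. Counting the back reactions, regeneration comes to 1.45 s⁻¹ and use to 0.704 s⁻¹, so the share drops to 67.4%.

The flask also starts with no fresh carrier, so join the two ends. The start lags by 0.436 s and the steady run needs 0.878 s, which puts the mark at 1.31 s. Then 4.90% of the gap is still open, and my share is 64.1%.

The rate follows fresh carrier, so my order starts at one. A percent more catalyst reaches the mark sooner, which takes off 0.104. It also ties up more salt, which takes off 0.0492. My order is 0.847.

The forecast says fresh carrier at 66%, with order 0.84, holding that “roughly two-thirds of the catalyst sits as fresh carrier”. Its share stands higher than mine.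

The simulation gives fresh carrier at 64.8%, with spent carrier at 35.2%, and an order of 0.85.

In this flask, by 3.00 s, fresh carrier held 67.1% of the catalyst charged, with product at 12.5% of the substrate charged. Through 30.0 s both went on while substrate fell to 43.7% and salt to 39.1%, with fresh carrier at 63.4%. With twice the salt, the fresh share as charged rises from 70.8% to 82.9%. In that flask I reckon regeneration at the mark at 3.06 s⁻¹ and use at 0.711 s⁻¹. With its lag, my share there comes to 79.6%, a rate factor of 1.24, and the simulated flask gives 1.25.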